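**Retrosynthetic overview**

1. The diacid comes from its bis(methyl ester) C2 silyl ether; the C13=C14 enoate comes from a C13 methyl ketone by Horner–Wadsworth–Emmons olefination.
2. Key disconnection C9–C11: Hosomi–Sakurai addition of a ring B allylsilane (C9=C8–C17H2–SiMe3) to but-3-en-2-one. It is possible because the exocyclic methylene C17=C8 of ring B stands next to C9 and 1,5 to C13: C17–C8–C9 is an allyl unit and C17=C8–C9–C11–C12–C13(=O) a δ,ε-unsaturated ketone.
3. The allylsilane comes from the C8 enol triflate, made by Me2CuLi addition (C20, cis ring fusion) to a C8 enone that is the Birch product of an anisole: ring B is carried as an arene whose oxygen marks C8.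
4. Ring A is closed onto that arene by an intramolecular Heck reaction (C4–C5, quaternary C4); its C2 carbinol, from (S)-epichlorohydrin, relays stereochemistry to C4, C5, C10 and C9.
5. Ring order: ring B (bought as an arene) → ring A (Heck) → ring B dearomatised and functionalised.

Key step: step 11

Remark and assumption: labdane numbering is used (ring A = C1–C5 and C10, ring B = C5–C10, C17 = methylene carbon on C8, C18 = methyl on C4, C19 = carboxyl carbon on C4, C20 = methyl on C10; the target is cis-fused, with H5, C18, C20, the C2 oxygen and the C9 side chain on one face and C19 on the other); 4-bromo-3-iodoanisole and isomerically pure (E)-2-bromobut-2-ene are taken as catalogue compounds.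

**Route**

Step 1
Reactants: 1 4-bromo-3-iodoanisole; 2 (S)-epichlorohydrin
Product: 5 (S)-2-(2-bromo-5-methoxybenzyl)oxirane, via aryl Grignard reagent 3 (not isolated), via chloromagnesium alkoxide 4 (not isolated)
Conditions: i-PrMgCl·LiCl, THF, −30 °C; CuI (10 mol %), 2, −30 → 0 °C; then aq NaOH, rt
Reagents that add atoms: none
Why: Iodine–magnesium exchange is confined to the C–I bond, the CuI-catalysed Grignard reagent opens the epoxide of 2 at its CH2 terminus (SN2) and hydroxide recloses the chlorohydrin (intramolecular Williamson reaction), so the untouched stereocentre of 2 becomes C2 of the target.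

Step 2
Reactants: 5 (S)-2-(2-bromo-5-methoxybenzyl)oxirane; 6 (E)-2-bromobut-2-ene
Product: 9 (2R,4E)-1-(2-bromo-5-methoxyphenyl)-4-methylhex-4-en-2-ol, via alkenyllithium 7 (not isolated), via alkenyl Grignard reagent 8 (not isolated)
Conditions: 6, t-BuLi (2 equiv), Et2O, −78 °C; MgBr2·OEt2, −78 → −30 °C; CuI (10 mol %), 5, THF, −30 → 0 °C; H2O
Reagents that add atoms: none
Why: Bromine–lithium exchange with retention, transmetalation and CuI-catalysed SN2 opening of the terminal epoxide at its CH2 group attach C4, C18 and C19 as a trisubstituted alkene placed for 6-exo cyclisation, the carbinol centre not being involved.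

Step 3
Reactants: 9 (2R,4E)-1-(2-bromo-5-methoxyphenyl)-4-methylhex-4-en-2-ol
Product: 10 {[(2R,4E)-1-(2-bromo-5-methoxyphenyl)-4-methylhex-4-en-2-yl]oxy}triisopropylsilane
Conditions: i-Pr3SiOTf, 2,6-lutidine, CH2Cl2, 0 °C
Reagents that add atoms: triisopropylsilyl trifluoromethanesulfonate, CC(C)[Si](OS(=O)(=O)C(F)(F)F)(C(C)C)C(C)C
Why: Standard silylation of a secondary alcohol with a silyl triflate gives a bulky ether that later anchors ring A with the C2 oxygen equatorial and tolerates dissolving metal, Lewis acid and base.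

Step 4
Reactants: 10 {[(2R,4E)-1-(2-bromo-5-methoxyphenyl)-4-methylhex-4-en-2-yl]oxy}triisopropylsilane
Product: 11 triisopropyl{[(2S,4S)-7-methoxy-4-methyl-4-vinyl-1,2,3,4-tetrahydronaphthalen-2-yl]oxy}silane
Conditions: Pd(OAc)2 (10 mol %), PPh3 (25 mol %), K2CO3, DMF, 90 °C
Reagents that add atoms: none
Why: The intramolecular 6-exo-trig Heck reaction (oxidative addition, syn-carbopalladation of the trisubstituted alkene, β-hydride elimination towards the methyl group) closes ring A and creates the quaternary C4; in the chair-like insertion transition state the silyloxy group is equatorial and the palladium-bearing carbon (future C19) axial, which should place the vinyl group trans and C18 cis to the C2 oxygen.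

Step 5
Reactants: 11 triisopropyl{[(2S,4S)-7-methoxy-4-methyl-4-vinyl-1,2,3,4-tetrahydronaphthalen-2-yl]oxy}silane
Product: 12 (1R,3S)-6-methoxy-1-methyl-3-[(triisopropylsilyl)oxy]-1,2,3,4-tetrahydronaphthalene-1-carbaldehyde
Conditions: O3, CH2Cl2/MeOH, −78 °C (indicator end point); Me2S, −78 °C → rt
Reagents that add atoms: ozone, [O-][O+]=O
Why: Ozonolysis with reductive work-up cleaves the only non-aromatic C=C bond to the non-enolisable neopentyl aldehyde, the anisole ring reacting far more slowly than the monosubstituted alkene at −78 °C.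

Step 6
Reactants: 12 (1R,3S)-6-methoxy-1-methyl-3-[(triisopropylsilyl)oxy]-1,2,3,4-tetrahydronaphthalene-1-carbaldehyde
Product: 13 (1R,3S)-6-methoxy-1-methyl-3-[(triisopropylsilyl)oxy]-1,2,3,4-tetrahydronaphthalene-1-carboxylic acid
Conditions: NaClO2, NaH2PO4, 2-methylbut-2-ene, t-BuOH/H2O, rt
Reagents that add atoms: sodium chlorite, [Na+].[O-]Cl=O
Why: Pinnick oxidation converts the aldehyde into the C19 acid without touching the silyl ether or the arene, the alkene scavenger removing hypochlorite.

Step 7
Reactants: 13 (1R,3S)-6-methoxy-1-methyl-3-[(triisopropylsilyl)oxy]-1,2,3,4-tetrahydronaphthalene-1-carboxylic acid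
Product: 16 (1R,3S,8aS)-1-methyl-6-oxo-3-[(triisopropylsilyl)oxy]-1,2,3,4,6,7,8,8a-octahydronaphthalene-1-carboxylic acid, via dihydroanisole acid 14 (not isolated), via unconjugated enone acid 15 (not isolated)
Conditions: Li, NH3(l), t-BuOH, THF, −78 °C; NH4Cl; then 2 M HCl, THF, rt
Reagents that add atoms: water, O
Why: Birch reduction of the anisole (the carboxylate is inert) gives the 2,5-dihydroanisole with the tetrasubstituted C5=C10 bond, and acid hydrolysis of the enol ether followed by conjugation gives the C8 enone; C5 is set under equilibrating conditions, where protonation anti to the axial carboxyl group and the need to keep the C2 silyloxy and C18 groups equatorial both favour H5 cis to C18.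

Step 8
Reactants: 16 (1R,3S,8aS)-1-methyl-6-oxo-3-[(triisopropylsilyl)oxy]-1,2,3,4,6,7,8,8a-octahydronaphthalene-1-carboxylic acid
Product: 17 methyl (1R,3S,8aS)-1-methyl-6-oxo-3-[(triisopropylsilyl)oxy]-1,2,3,4,6,7,8,8a-octahydronaphthalene-1-carboxylate
Conditions: MeI, K2CO3, DMF, rt
Reagents that add atoms: iodomethane, CI
Why: O-alkylation of the carboxylate (SN2 on iodomethane) is insensitive to the hindrance of the neopentyl acid, and the basic medium would also reopen by β-elimination any lactone formed by conjugate addition of the acid to the enone.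

Step 9
Reactants: 17 methyl (1R,3S,8aS)-1-methyl-6-oxo-3-[(triisopropylsilyl)oxy]-1,2,3,4,6,7,8,8a-octahydronaphthalene-1-carboxylate
Product: 19 methyl (1R,3S,4aS,8aS)-1,4a-dimethyl-3-[(triisopropylsilyl)oxy]-6-{[(trifluoromethyl)sulfonyl]oxy}-1,2,3,4,4a,7,8,8a-octahydronaphthalene-1-carboxylate, via lithium enolate 18 (not isolated)
Conditions: Me2CuLi (from MeLi and CuI), Et2O, −78 → 0 °C; then N-(5-chloropyridin-2-yl)bis(trifluoromethanesulfonyl)imide, THF, −78 → 0 °C
Reagents that add atoms: lithium dimethylcuprate, [Li+].C[Cu-]C; N-(5-chloropyridin-2-yl)bis(trifluoromethanesulfonyl)imide, O=S(=O)(N(c1ccc(Cl)cn1)S(=O)(=O)C(F)(F)F)C(F)(F)F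
Why: Conjugate addition of the Gilman reagent to the β,β-disubstituted enone delivers C20 to C10 by axial attack anti to C4 and away from the axial C19 ester, which should give the cis ring fusion (C20 cis to H5), and the regiodefined enolate is trapped on oxygen so that the double bond is fixed at C8=C9.

Step 10
Reactants: 19 methyl (1R,3S,4aS,8aS)-1,4a-dimethyl-3-[(triisopropylsilyl)oxy]-6-{[(trifluoromethyl)sulfonyl]oxy}-1,2,3,4,4a,7,8,8a-octahydronaphthalene-1-carboxylate
Product: 20 methyl (1R,3S,4aR,8aS)-1,4a-dimethyl-3-[(triisopropylsilyl)oxy]-6-[(trimethylsilyl)methyl]-1,2,3,4,4a,7,8,8a-octahydronaphthalene-1-carboxylate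
Conditions: Me3SiCH2MgCl, Pd(PPh3)4 (5 mol %), THF, 0 °C → rt
Reagents that add atoms: (trimethylsilyl)methylmagnesium chloride, C[Si](C)(C)C[Mg]Cl
Why: Kumada cross-coupling of the alkenyl triflate with the silylmethyl Grignard reagent under zerovalent palladium catalysis puts C17 in place as an allylsilane, the hindered neopentyl ester not being attacked at this temperature.

Step 11
Reactants: 20 methyl (1R,3S,4aR,8aS)-1,4a-dimethyl-3-[(triisopropylsilyl)oxy]-6-[(trimethylsilyl)methyl]-1,2,3,4,4a,7,8,8a-octahydronaphthalene-1-carboxylate; 21 but-3-en-2-one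
Product: 22 methyl (1R,3S,4aR,5S,8aS)-1,4a-dimethyl-6-methylidene-5-(3-oxobutyl)-3-[(triisopropylsilyl)oxy]decahydronaphthalene-1-carboxylate
Conditions: TiCl4 (1.2 equiv), 2,6-di-tert-butyl-4-methylpyridine (0.3 equiv), CH2Cl2, −78 °C; aq NaHCO3
Reagents that add atoms: none
Why: TiCl4 activates the carbonyl group of 21, C9 (the γ-carbon of the allylsilane) attacks the terminal carbon of the enone (future C11) while the C17–Si bond stabilises the developing positive charge at C8, and chloride-assisted loss of the silyl group leaves the C8=C17 methylene and a titanium enolate that is protonated on work-up. This is an anti-SE2' Hosomi–Sakurai conjugate allylation, whose closest precedent is the TiCl4-mediated addition of (cyclohex-1-enylmethyl)silanes to enones to give 2-substituted methylenecyclohexanes; no ring is closed. The one new stereocentre, C9, should be set by the cis-fused skeleton: ring A, with C4 axial on ring B and carrying the ester, is folded under one face of ring B and is 1,3-related to C9, so the activated enone can reach C9 only from the convex face that carries H5 and C20, which puts C11 equatorial and cis to C20 as in the target. The step needs γ-attack of the allyl unit (secured by the β-silicon effect, which makes C9 the only nucleophilic terminus), 1,4- and not 1,2-addition to 21 (secured by the TiCl4/allylsilane pairing) and no protodesilylation (anhydrous conditions, low temperature, hindered pyridine as proton scavenger). In one operation it forms the C9–C11 bond, fixes the last ring stereocentre, unveils the 8(17)-methylene without any carbonyl olefination next to C9 and brings in four of the six missing side-chain carbons.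

Step 12
Reactants: 22 methyl (1R,3S,4aR,5S,8aS)-1,4a-dimethyl-6-methylidene-5-(3-oxobutyl)-3-[(triisopropylsilyl)oxy]decahydronaphthalene-1-carboxylate; 23 trimethyl phosphonoacetate
Product: 24 methyl (1R,3S,4aR,5S,8aS)-5-[(3E)-5-methoxy-3-methyl-5-oxopent-3-en-1-yl]-1,4a-dimethyl-6-methylidene-3-[(triisopropylsilyl)oxy]decahydronaphthalene-1-carboxylate
Conditions: 23, NaH, THF, 0 °C; then 22, 0 → 60 °C
Reagents that add atoms: none
Why: Horner–Wadsworth–Emmons olefination of the methyl ketone with the stabilised phosphonate anion creates C13=C14 and should favour the (E)-isomer, in which the ester is trans to the larger C12 chain, the minor (Z)-isomer being removable by chromatography.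

Step 13
Reactants: 24 methyl (1R,3S,4aR,5S,8aS)-5-[(3E)-5-methoxy-3-methyl-5-oxopent-3-en-1-yl]-1,4a-dimethyl-6-methylidene-3-[(triisopropylsilyl)oxy]decahydronaphthalene-1-carboxylate
Product: 25 methyl (1R,3S,4aR,5S,8aS)-3-hydroxy-5-[(3E)-5-methoxy-3-methyl-5-oxopent-3-en-1-yl]-1,4a-dimethyl-6-methylidenedecahydronaphthalene-1-carboxylate
Conditions: n-Bu4NF, THF, rt → 45 °C
Reagents that add atoms: none
Why: Fluoride-induced cleavage of the Si–O bond frees the C2 alcohol with retention, the alkenes and esters being inert to fluoride.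

Step 14
Reactants: 25 methyl (1R,3S,4aR,5S,8aS)-3-hydroxy-5-[(3E)-5-methoxy-3-methyl-5-oxopent-3-en-1-yl]-1,4a-dimethyl-6-methylidenedecahydronaphthalene-1-carboxylate
Product: 27 (1R,3S,4aR,5S,8aS)-5-[(3E)-4-carboxy-3-methylbut-3-en-1-yl]-3-hydroxy-1,4a-dimethyl-6-methylidenedecahydronaphthalene-1-carboxylic acid, via C15 acid C19 methyl ester 26 (not isolated)
Conditions: LiOH, THF/MeOH/H2O, rt; evaporation; NaSEt, DMF, 80 °C; aq HCl to pH 3
Reagents that add atoms: lithium hydroxide, [Li+].[OH-]
Why: Saponification removes the unhindered C15 methyl ester, and the axial neopentyl C19 methyl ester, inert to hydroxide, is then cleaved by SN2 attack of thiolate on its O-methyl group; the enoate is by then a carboxylate, so thiolate conjugate addition and E/Z scrambling are not expected, and no stereocentre is touched.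

**Compound list**

1 | 4-bromo-3-iodoanisole | COc1ccc(Br)c(I)c1 | starting material
2 | (S)-epichlorohydrin | ClC[C@@H]1CO1 | starting material
3 | (2-bromo-5-methoxyphenyl)magnesium chloride | COc1ccc(Br)c([Mg]Cl)c1 | intermediate
4 | chloromagnesium alkoxide of (S)-1-(2-bromo-5-methoxyphenyl)-3-chloropropan-2-ol | COc1ccc(Br)c(c1)C[C@H](O[Mg]Cl)CCl | intermediate
5 | (S)-2-(2-bromo-5-methoxybenzyl)oxirane | COc1ccc(Br)c(c1)C[C@H]1CO1 | intermediate
6 | (E)-2-bromobut-2-ene | C/C=C(/Br)C | starting material
7 | but-2-en-2-yllithium (lithium in place of bromine, geometry retained) | C/C=C(/[Li])C | intermediate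
8 | but-2-en-2-ylmagnesium bromide (same geometry) | C/C=C(/[Mg]Br)C | intermediate
9 | (2R,4E)-1-(2-bromo-5-methoxyphenyl)-4-methylhex-4-en-2-ol | COc1ccc(Br)c(c1)C[C@H](O)C/C(C)=C/C | intermediate
10 | {[(2R,4E)-1-(2-bromo-5-methoxyphenyl)-4-methylhex-4-en-2-yl]oxy}triisopropylsilane | COc1ccc(Br)c(c1)C[C@H](O[Si](C(C)C)(C(C)C)C(C)C)C/C(C)=C/C | intermediate
11 | triisopropyl{[(2S,4S)-7-methoxy-4-methyl-4-vinyl-1,2,3,4-tetrahydronaphthalen-2-yl]oxy}silane (silyloxy cis to the methyl group) | COc1ccc2c(c1)C[C@H](O[Si](C(C)C)(C(C)C)C(C)C)C[C@@]2(C)C=C | intermediate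
12 | (1R,3S)-6-methoxy-1-methyl-3-[(triisopropylsilyl)oxy]-1,2,3,4-tetrahydronaphthalene-1-carbaldehyde | COc1ccc2c(c1)C[C@H](O[Si](C(C)C)(C(C)C)C(C)C)C[C@@]2(C)C=O | intermediate
13 | (1R,3S)-6-methoxy-1-methyl-3-[(triisopropylsilyl)oxy]-1,2,3,4-tetrahydronaphthalene-1-carboxylic acid | COc1ccc2c(c1)C[C@H](O[Si](C(C)C)(C(C)C)C(C)C)C[C@@]2(C)C(=O)O | intermediate
14 | (1R,3S)-6-methoxy-1-methyl-3-[(triisopropylsilyl)oxy]-1,2,3,4,5,8-hexahydronaphthalene-1-carboxylic acid | COC1=CCC2=C(C1)C[C@H](O[Si](C(C)C)(C(C)C)C(C)C)C[C@@]2(C)C(=O)O | intermediate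
15 | (1R,3S)-1-methyl-6-oxo-3-[(triisopropylsilyl)oxy]-1,2,3,4,5,6,7,8-octahydronaphthalene-1-carboxylic acid | O=C1CCC2=C(C1)C[C@H](O[Si](C(C)C)(C(C)C)C(C)C)C[C@@]2(C)C(=O)O | intermediate
16 | (1R,3S,8aS)-1-methyl-6-oxo-3-[(triisopropylsilyl)oxy]-1,2,3,4,6,7,8,8a-octahydronaphthalene-1-carboxylic acid (C8 enone, H5 cis to C18) | O=C1CC[C@H]2C(=C1)C[C@H](O[Si](C(C)C)(C(C)C)C(C)C)C[C@@]2(C)C(=O)O | intermediate
17 | methyl (1R,3S,8aS)-1-methyl-6-oxo-3-[(triisopropylsilyl)oxy]-1,2,3,4,6,7,8,8a-octahydronaphthalene-1-carboxylate | O=C1CC[C@H]2C(=C1)C[C@H](O[Si](C(C)C)(C(C)C)C(C)C)C[C@@]2(C)C(=O)OC | intermediate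
18 | lithium C8 enolate of the cis-fused C10-methylated ketone (C8–OLi, C8=C9, C20 cis to H5) | C1(O[Li])CC[C@H]2[C@](C)(C[C@H](O[Si](C(C)C)(C(C)C)C(C)C)C[C@@]2(C)C(=O)OC)C=1 | intermediate
19 | methyl (1R,3S,4aS,8aS)-1,4a-dimethyl-3-[(triisopropylsilyl)oxy]-6-{[(trifluoromethyl)sulfonyl]oxy}-1,2,3,4,4a,7,8,8a-octahydronaphthalene-1-carboxylate | C1(OS(=O)(=O)C(F)(F)F)CC[C@H]2[C@](C)(C[C@H](O[Si](C(C)C)(C(C)C)C(C)C)C[C@@]2(C)C(=O)OC)C=1 | intermediate
20 | methyl (1R,3S,4aR,8aS)-1,4a-dimethyl-3-[(triisopropylsilyl)oxy]-6-[(trimethylsilyl)methyl]-1,2,3,4,4a,7,8,8a-octahydronaphthalene-1-carboxylate | C1(C[Si](C)(C)C)CC[C@H]2[C@](C)(C[C@H](O[Si](C(C)C)(C(C)C)C(C)C)C[C@@]2(C)C(=O)OC)C=1 | intermediate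
21 | but-3-en-2-one | CC(=O)C=C | starting material
22 | methyl (1R,3S,4aR,5S,8aS)-1,4a-dimethyl-6-methylidene-5-(3-oxobutyl)-3-[(triisopropylsilyl)oxy]decahydronaphthalene-1-carboxylate | C=C1CC[C@H]2[C@](C)(C[C@H](O[Si](C(C)C)(C(C)C)C(C)C)C[C@@]2(C)C(=O)OC)[C@H]1CCC(C)=O | intermediate
23 | trimethyl phosphonoacetate | COC(=O)CP(=O)(OC)OC | starting material
24 | methyl (1R,3S,4aR,5S,8aS)-5-[(3E)-5-methoxy-3-methyl-5-oxopent-3-en-1-yl]-1,4a-dimethyl-6-methylidene-3-[(triisopropylsilyl)oxy]decahydronaphthalene-1-carboxylate | C=C1CC[C@H]2[C@](C)(C[C@H](O[Si](C(C)C)(C(C)C)C(C)C)C[C@@]2(C)C(=O)OC)[C@H]1CC/C(C)=C/C(=O)OC | intermediate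
25 | methyl (1R,3S,4aR,5S,8aS)-3-hydroxy-5-[(3E)-5-methoxy-3-methyl-5-oxopent-3-en-1-yl]-1,4a-dimethyl-6-methylidenedecahydronaphthalene-1-carboxylate | C=C1CC[C@H]2[C@](C)(C[C@H](O)C[C@@]2(C)C(=O)OC)[C@H]1CC/C(C)=C/C(=O)OC | intermediate
26 | C15 carboxylic acid of 25 with the C19 methyl ester still in place | C=C1CC[C@H]2[C@](C)(C[C@H](O)C[C@@]2(C)C(=O)OC)[C@H]1CC/C(C)=C/C(=O)O | intermediate
27 | (1R,3S,4aR,5S,8aS)-5-[(3E)-4-carboxy-3-methylbut-3-en-1-yl]-3-hydroxy-1,4a-dimethyl-6-methylidenedecahydronaphthalene-1-carboxylic acid | C=C1CC[C@H]2[C@](C)(C[C@H](O)C[C@@]2(C)C(=O)O)[C@H]1CC/C(C)=C/C(=O)O | target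

**Step count and risks**

Total step count: 14. Longest linear sequence: 14 steps (from 1; the partners 2, 6, 21 and 23 are bought).

Steps most likely to fail:

1. Step 11. What may go wrong: poor facial selectivity at C9 (both faces of the C8=C9 bond are encumbered, one by ring A and one by C20), or protodesilylation of the allylsilane before C–C bond formation. Fallback, from 17 back to 24, with C9 under thermodynamic control and the methylene made by carbonyl olefination: Me2CuLi with Me3SiCl converts 17 into the trimethylsilyl enol ether F1. TiCl4-mediated Mukaiyama–Michael addition of F1 to 21 gives the 8,13-diketone F2, in which C9 is epimerisable; brief mild base treatment (K2CO3, MeOH, 0 °C, short enough to avoid intramolecular aldol closure) should settle the side chain equatorial. Chemoselective Horner–Wadsworth–Emmons olefination of the unhindered methyl ketone with 23 gives the 8-oxo (E)-enoate F3. Wittig methylenation of the C8 ketone (Ph3P=CH2, THF) returns to 24.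

2. Step 9. What may go wrong: sluggish or face-unselective 1,4-addition at the hindered β,β-disubstituted carbon C10, or loss of enolate regiochemistry before O-sulfonylation. Fallback, from 17 back to 19, bringing C20 in through a cyclopropane: Luche reduction (NaBH4, CeCl3·7H2O, MeOH) should give the allylic alcohol F4 with the C8 hydroxyl cis to H5. Hydroxyl-directed Simmons–Smith cyclopropanation (Et2Zn, CH2I2) delivers CH2 to the same face and gives the cyclopropyl carbinol F5. Oxidation (Dess–Martin periodinane) gives the cyclopropyl ketone F6. Reductive cleavage (Li, NH3(l), THF, −78 °C, no proton donor) breaks the cyclopropane bond that overlaps with the carbonyl π-system (C9–CH2), leaving C20 on C10 and the same lithium enolate 18, which is trapped with the triflimide of step 9 to give 19.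

3. Step 4. What may go wrong: insufficient diastereofacial control in the migratory insertion (C4 epimer), or slow insertion into the trisubstituted alkene with competing hydrodebromination. Fallback, from 5 back to 12, with C4 as nucleophile and no ozonolysis: opening of 5 with lithiated propanal N,N-dimethylhydrazone (LDA, THF) gives the hydroxy hydrazone F7. Silylation (i-Pr3SiOTf, 2,6-lutidine) gives the silyl ether F8. Hydrazone hydrolysis (CuCl2, THF/H2O) gives the α-branched aldehyde F9. Pd-catalysed intramolecular α-arylation of the aldehyde (Pd(OAc)2, chiral bisphosphine such as BINAP matched to the C2 centre, Cs2CO3, DMF, 80 °C) forms the C4–C5 bond and the quaternary centre under catalyst control and gives 12 directly.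

Further compounds
F1 | step 11 | trimethylsilyl enol ether of the C10-methylated ketone (C8–OSiMe3, C8=C9) | C1(O[Si](C)(C)C)CC[C@H]2[C@](C)(C[C@H](O[Si](C(C)C)(C(C)C)C(C)C)C[C@@]2(C)C(=O)OC)C=1
F2 | step 11 | 8,13-diketone (C8 ketone, C9 3-oxobutyl side chain equatorial) | O=C1CC[C@H]2[C@](C)(C[C@H](O[Si](C(C)C)(C(C)C)C(C)C)C[C@@]2(C)C(=O)OC)[C@H]1CCC(C)=O
F3 | step 11 | 8-oxo (E)-enoate | O=C1CC[C@H]2[C@](C)(C[C@H](O[Si](C(C)C)(C(C)C)C(C)C)C[C@@]2(C)C(=O)OC)[C@H]1CC/C(C)=C/C(=O)OC
F4 | step 9 | C8 allylic alcohol (hydroxyl cis to H5, C9=C10) | O[C@H]1CC[C@H]2C(=C1)C[C@H](O[Si](C(C)C)(C(C)C)C(C)C)C[C@@]2(C)C(=O)OC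
F5 | step 9 | 9,10-methano cyclopropyl carbinol (CH2 on the face of the C8 hydroxyl and H5) | O[C@H]1CC[C@H]2[C@]3(C[C@@H]13)C[C@H](O[Si](C(C)C)(C(C)C)C(C)C)C[C@@]2(C)C(=O)OC
F6 | step 9 | 9,10-methano cyclopropyl C8 ketone | O=C1CC[C@H]2[C@]3(C[C@@H]13)C[C@H](O[Si](C(C)C)(C(C)C)C(C)C)C[C@@]2(C)C(=O)OC
F7 | step 4 | N,N-dimethylhydrazone of (4R)-5-(2-bromo-5-methoxyphenyl)-4-hydroxy-2-methylpentanal (C2 epimer mixture) | COc1ccc(Br)c(c1)C[C@H](O)CC(C)/C=N/N(C)C
F8 | step 4 | triisopropylsilyl ether of F7 | COc1ccc(Br)c(c1)C[C@H](O[Si](C(C)C)(C(C)C)C(C)C)CC(C)/C=N/N(C)C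
F9 | step 4 | (4R)-5-(2-bromo-5-methoxyphenyl)-2-methyl-4-[(triisopropylsilyl)oxy]pentanal (C2 epimer mixture) | COc1ccc(Br)c(c1)C[C@H](O[Si](C(C)C)(C(C)C)C(C)C)CC(C)C=O
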